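**Route in one sentence:** a chiral-Lewis-acid-mediated benzilic ester ring contraction of the flat, achiral, fully substituted o-benzoquinone 4 extrudes one ring carbon as the methyl ester and creates the five-membered ring and its only stereocentre in one operation.

## Structural features

The target is a fully substituted cyclopent-2-en-1-one; its ring atoms are called C1–C5 here, the ester carbon C6 and the exocyclic enol carbon C7. C1 is the only stereocentre (S): a quaternary sp3 carbon that carries a methoxy group and the methyl ester C6 and is flanked by two sp2 ring carbons, C2 and C5. C2=C3 is a tetrasubstituted bis(enol ether) with two methoxy groups, C4 is the ring ketone, and C5 bears the exocyclic (Z)-enol C7(OH), which continues into an (E)-styryl group. C4=O, C5=C7 and the enol OH form the hydrogen-bonded, acidic, tautomeric enol of a 2-acyl-1,3-dicarbonyl unit; the C2 methoxy group is a vinylogous ester and the styryl ketone is a Michael acceptor, so strong nucleophiles and aqueous base are the main hazards. Because there is no second stereocentre, nothing in the substrate can relay chirality to C1, and because C1 cannot enolise it can be neither epimerised nor corrected once made. The real difficulty is therefore the absolute configuration of one isolated, fully substituted carbon in a ring in which every atom is functionalised. The feature that the key step exploits is the geminal pair on C1, an ether oxygen and the ester carbon C6, next to the dimethoxy alkene C2=C3: this is the footprint of a 1,2-dione C1(=O)–C6(=O) in a six-membered ring C1–C2–C3–C4–C5–C6 from which C6 has been extruded by a 1,2-shift of C5.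

## Logic of the disconnections

**9 ⇒ 7.** The O–H of the chelated enol is traced back to an O–CH3 bond on the C4 oxygen. The reason is that every earlier intermediate then lacks an acidic proton, and the six-membered precursor cannot tautomerise to an unreactive hydroxyquinone anion. Nothing is gained in skeleton; the gain is that the key step becomes possible. The forward step must cleave one O-methyl group out of five, which is asked of chelation to the C7 carbonyl.

**7 ⇒ 6.** The O–CH3 bond on the C1 oxygen is cut, because the ring contraction delivers this oxygen as a free tertiary carbinol. The forward step must alkylate a hindered tertiary alcohol without generating an alkoxide that adds to the styryl ketone.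

**6 ⇒ 4 (key).** The C1–C5 bond is cut, the C5–C6 bond is restored and methanol is removed from C6, so the ester carbon returns into the ring as a quinone carbonyl. This erases the stereocentre and turns the cyclopentane problem into an arene-substitution problem: 4 is flat, achiral and at the oxidation level of a pentaoxygenated benzene. The forward step must add methanol 1,2 to the C6 carbonyl under facial control by a chiral catalyst, and the 1,2-shift must outrun conjugate addition and reduction of the quinone.

**4 ⇒ 3.** The C1=O bond is cut back to C1–H and the ring is re-aromatised to a phenol whose hydroxyl sits on C6. The phenol has exactly one unsubstituted ortho carbon, so the position of the new oxygen is not in doubt. The forward step must oxygenate a hydrogen-bonded acylphenol ortho-selectively without touching the enone.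

**3 ⇒ 1 + 2.** The styryl C=C bond is cut (aldol condensation transform), which gives two catalogue compounds. The forward step must stop at the open chalcone and not close to the flavanone.

## Other disconnections considered

**Alternative 1:** Cut C5–C7, the first disconnection that comes to mind. The forward key step would be C-acylation of the enolate of methyl (1S)-1,2,3-trimethoxy-4-oxocyclopent-2-ene-1-carboxylate A1 with a cinnamoyl donor (or O-acylation followed by O-to-C acyl transfer). This step forms only an exocyclic bond and leaves the whole difficulty, the enantiopure quaternary α-methoxy ester in a fully oxygenated ring, inside A1. A1 would need its own asymmetric synthesis of at least the length of the whole chosen route, and C- versus O-acylation of its enolate adds a selectivity problem. The chosen plan settles ring and stereocentre together from an arene two steps from catalogue compounds.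

**Alternative 2:** Cut C1–C2. The forward key step would be a chiral-Lewis-acid-catalysed Nazarov 4π-conrotatory electrocyclisation of the cross-conjugated dienone A2, followed by loss of the C2 proton; this would give the target directly. A2 is a doubly O-methylated tetracarbonyl compound, so its preparation needs regiocontrolled enol-ether formation at several competing oxygens. The geometry of its tetrasubstituted push–pull alkene (the future C5=C1) translates directly into the configuration of C1 under a given torquoselectivity, and such alkenes are expected to isomerise under Lewis acid, so enantiopurity would be tied to a labile geometry. The terminus C1 also carries both a donor and an acceptor, a mismatched polarisation for ring closure to a quaternary carbon. The quinone 4 has no geometric isomers and is two steps from 1.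

**Alternative 3:** Cut C1–C5 and C4–C5, a (4+1) annulation. Dimethyl squarate A3 would be converted into the cyclobutenone A4 (addition of a methoxycarbonyl anion equivalent, then O-methylation). Thermal 4π ring opening would give the vinylketene A5, which would be intercepted by the acyl sulfonium ylide A6; the ylide carbon becomes C5. The ring is formed neatly, but C1 is created from a planar dienolate with no element able to control its configuration, since the only stereogenic element that could be introduced (a chiral ylide) ends up at the sp2 carbon C5. The closure is a 5-(enolendo)-exo-tet alkylation, which is stereoelectronically disfavoured, and a stabilised acyl ylide is expected to stop at the C-acylated ylide. The route also needs more steps to A4 than the chosen route needs in total.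

Key step: step 3

**Remarks on the chemistry.**
- Compound 1 is taken as purchasable; it is otherwise the Friedel–Crafts acetylation product of 3,4,5-trimethoxyphenol.
- The 2-acyl-1,3-dicarbonyl unit of the target is one chelated enol system; it is drawn as the exocyclic (Z)-enol of the given SMILES.
- The facial control in step 3 follows from the 1,2-dione binding model, by analogy with nucleophile additions to 1,2-dicarbonyl chelates of this catalyst family; the ligand enantiomer is chosen to give (S)-6.

## Steps

**Step 1**
Reactants: 1 1-(6-hydroxy-2,3,4-trimethoxyphenyl)ethan-1-one; 2 benzaldehyde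
Product: 3 (2E)-1-(6-hydroxy-2,3,4-trimethoxyphenyl)-3-phenylprop-2-en-1-one
Conditions: KOH (50% aq.), EtOH, 0 °C → rt; then 1 M HCl, 0 °C
Reagents that add atoms: none
Why: Claisen–Schmidt (crossed aldol) condensation: the methyl ketone enolate of the phenoxide of 1 adds to the non-enolisable aldehyde 2 and the aldol dehydrates by E1cB to the conjugated (E)-enone, the thermodynamic geometry; in strong base the open chalcone phenoxide is favoured over the flavanone, and cold acidification should return 3.

**Step 2**
Reactants: 3 (2E)-1-(6-hydroxy-2,3,4-trimethoxyphenyl)-3-phenylprop-2-en-1-one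
Product: 4 3,4,5-trimethoxy-6-[(2E)-3-phenylprop-2-enoyl]cyclohexa-3,5-diene-1,2-dione
Conditions: IBX (1.2 equiv), DMF, rt, dark; rapid non-basic work-up
Reagents that add atoms: 2-iodoxybenzoic acid (IBX), O=C1OI(=O)(O)c2ccccc12
Why: Ortho-selective oxidation of a phenol to an o-quinone by a pentavalent iodine reagent: the phenol oxygen exchanges onto iodine, an iodine-bound oxygen is delivered intramolecularly to the only unsubstituted ring carbon, and the catechol-level species is oxidised further with release of monovalent-iodine 2-iodobenzoic acid; the enone and the methyl ethers are inert to IBX at room temperature, and 4 is flat and achiral.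

**Step 3**
Reactants: 4 3,4,5-trimethoxy-6-[(2E)-3-phenylprop-2-enoyl]cyclohexa-3,5-diene-1,2-dione
Product: 6 methyl (1S)-1-hydroxy-2,3,4-trimethoxy-5-[(2E)-3-phenylprop-2-enoyl]cyclopenta-2,4-diene-1-carboxylate, via hemiketal 5 (not isolated)
Conditions: Cu(OTf)2 (10 mol %), tBu-box [2,2′-(propane-2,2-diyl)bis(4-tert-butyl-4,5-dihydro-1,3-oxazole)] (11 mol %, whichever enantiomer delivers the (1S) product), MeOH (5 equiv), 4 Å MS, CH2Cl2, −40 → 0 °C
Reagents that add atoms: methanol, CO
Why: Proposed new method: an enantioselective, Lewis-acid-catalysed benzilic ester ring contraction of an o-benzoquinone with neutral methanol. The divalent copper bis(oxazoline) complex chelates 4 through the C6 carbonyl oxygen and a neighbouring carbonyl oxygen, methanol adds to the Re face of C6 (the more electrophilic quinone carbonyl, because the donor methoxy group on C4 is shared with the C7 carbonyl) and gives the copper-bound hemiketal 5, whose alkoxide then pushes ring carbon C5 from C6 to C1, so that C6 leaves the ring as the methyl ester and C1 becomes the tertiary carbinol. The closest known reaction types are the base-mediated benzilic acid and ester ring contractions of cyclic 1,2-diones and the chiral-Lewis-acid-catalysed enantioselective α-ketol (acyloin) rearrangements, of which this is the hemiketal version. The five-membered ring is closed by contraction and not end to end: a suprafacial anionic 1,2-shift through a three-centre C6–C5–C1 transition state (formally a 3-exo-trig attack of C5 on the C1 carbonyl with cleavage of C5–C6), so no ring-closure rule is strained. The one new stereocentre, C1, is controlled by the catalyst: the metal-bound hemiketal oxygen stays near the plane of the accepting C1 carbonyl, the new methoxy group is pseudo-axial, C6 tips out of the ring toward that face and the ester ends on the face that methanol attacked, so (R)-5 should give (S)-6. The step needs 1,2-addition in place of conjugate addition or substitution, which the substrate secures because every other ring position is substituted and exchange of a ring methoxy group by methanol is degenerate. It also needs attack at C6 and not at C1, which would give the same constitution but, under a twofold-symmetric catalyst, the opposite configuration; the electronic bias of C6 and its ability to join both the 1,2- and the 1,3-dicarbonyl chelate are the basis for this. Without added base the uncatalysed racemic pathway should be slow, and the exchange of a cis-dione for an ester and a push–pull acylcyclopentadiene makes the shift irreversible.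

**Step 4**
Reactants: 6 methyl (1S)-1-hydroxy-2,3,4-trimethoxy-5-[(2E)-3-phenylprop-2-enoyl]cyclopenta-2,4-diene-1-carboxylate
Product: 7 methyl (1S)-1,2,3,4-tetramethoxy-5-[(2E)-3-phenylprop-2-enoyl]cyclopenta-2,4-diene-1-carboxylate
Conditions: MeI (10 equiv), Ag2O (3 equiv), 4 Å MS, CH2Cl2, rt → 40 °C, dark
Reagents that add atoms: iodomethane, CI
Why: Purdie-type Williamson O-methylation: Ag2O activates MeI and takes up HI, so the tertiary α-hydroxy ester is alkylated without a free alkoxide that could add to the styryl ketone, and 6 has no other O–H or acidic C–H; no bond to C1 is touched and ionisation at C1 would give an antiaromatic cyclopentadienyl cation, so the configuration is retained.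

**Step 5**
Reactants: 7 methyl (1S)-1,2,3,4-tetramethoxy-5-[(2E)-3-phenylprop-2-enoyl]cyclopenta-2,4-diene-1-carboxylate
Product: 9 methyl (1S,5Z)-5-[(2E)-1-hydroxy-3-phenylprop-2-en-1-ylidene]-1,2,3-trimethoxy-4-oxocyclopent-2-ene-1-carboxylate, via dichloroboron chelate 8 (not isolated)
Conditions: BCl3 (1.1 equiv), CH2Cl2, −78 → −20 °C; then H2O, 0 °C
Reagents that add atoms: none
Why: Chelation-controlled demethylation of a methoxy group next to an acyl carbonyl: BCl3 binds the electron-rich C7 carbonyl oxygen, closes a six-membered O,O-chelate with the C4 methoxy oxygen, and chloride attacks that oxonium-like methyl group by SN2 to give 8, which water hydrolyses to the chelated enol 9; the C2 and C3 methoxy groups cannot chelate, the C4 oxygen is retained and C1 is untouched.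

## Compound list

1 | 1-(6-hydroxy-2,3,4-trimethoxyphenyl)ethan-1-one | CC(=O)c1c(O)cc(OC)c(OC)c1OC | starting material
2 | benzaldehyde | O=Cc1ccccc1 | starting material
3 | (2E)-1-(6-hydroxy-2,3,4-trimethoxyphenyl)-3-phenylprop-2-en-1-one | O=C(/C=C/c1ccccc1)c1c(O)cc(OC)c(OC)c1OC | intermediate
4 | 3,4,5-trimethoxy-6-[(2E)-3-phenylprop-2-enoyl]cyclohexa-3,5-diene-1,2-dione | O=C1C(=O)C(OC)=C(OC)C(OC)=C1C(=O)/C=C/c1ccccc1 | intermediate
5 | (6R)-6-hydroxy-2,3,4,6-tetramethoxy-5-[(2E)-3-phenylprop-2-enoyl]cyclohexa-2,4-dien-1-one (hemiketal, catalyst-bound) | O=C1[C@](O)(OC)C(C(=O)/C=C/c2ccccc2)=C(OC)C(OC)=C1OC | intermediate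
6 | methyl (1S)-1-hydroxy-2,3,4-trimethoxy-5-[(2E)-3-phenylprop-2-enoyl]cyclopenta-2,4-diene-1-carboxylate | COC(=O)[C@@]1(O)C(OC)=C(OC)C(OC)=C1C(=O)/C=C/c1ccccc1 | intermediate
7 | methyl (1S)-1,2,3,4-tetramethoxy-5-[(2E)-3-phenylprop-2-enoyl]cyclopenta-2,4-diene-1-carboxylate | COC(=O)[C@@]1(OC)C(OC)=C(OC)C(OC)=C1C(=O)/C=C/c1ccccc1 | intermediate
8 | dichloroboron chelate of 9 (BCl2 bridging the C4 and C7 oxygens, S at C1) | COC(=O)[C@@]1(OC)C(OC)=C(OC)C2=C1C(/C=C/c1ccccc1)=[O+][B-](Cl)(Cl)O2 | intermediate
9 | methyl (1S,5Z)-5-[(2E)-1-hydroxy-3-phenylprop-2-en-1-ylidene]-1,2,3-trimethoxy-4-oxocyclopent-2-ene-1-carboxylate | COC(=O)[C@@]1(OC)C(OC)=C(OC)C(=O)/C1=C(O)/C=C/c1ccccc1 | target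

## Step count and least certain steps

Total step count: 5. Longest linear sequence: 5 steps (1 → 3 → 4 → 6 → 7 → 9).

**Step 3 (key step, proposed new method).** The most likely failure is erosion of enantioselectivity. Methanol addition at C1 instead of C6 converges on the same constitution but, under a twofold-symmetric catalyst, on the opposite configuration, and the substrate can bind either as a 1,2- or as a 1,3-dicarbonyl chelate. Further hazards are slow turnover through product chelation and reduction of the strongly oxidising quinone by hydride transfer from coordinated methanol. Fallback with known chemistry, from 4 back to 6: the ring contraction is run as a classical alkoxide-mediated benzilic ester rearrangement (NaOMe, MeOH–THF, −40 °C, AcOH quench), which should give the racemic hydroxy ester F1. Preparative chromatography on a chiral stationary phase (cellulose tris(3,5-dimethylphenylcarbamate)) then separates 6, where the route is rejoined, from its (1R)-enantiomer F2, which is discarded.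

**Step 2.** Oxygen transfer may be slow or misdirected because the phenol is hydrogen-bonded to, and deactivated by, the ortho acyl group. Oxidative demethylation at the para methoxy group (towards a p-quinone) and decomposition of the electrophilic o-quinone on work-up are the competing processes. Fallback, from 1 back to 4, installs the oxygen stepwise before the enone exists. Rieche formylation (Cl2CHOMe, TiCl4, CH2Cl2, 0 °C) at the single free ring position should give 3-acetyl-2-hydroxy-4,5,6-trimethoxybenzaldehyde F3. Dakin oxidation (H2O2, NaOH, 0 °C) converts the formyl group into a hydroxyl and gives 1-(2,3-dihydroxy-4,5,6-trimethoxyphenyl)ethan-1-one F4. Claisen–Schmidt condensation with 2 (KOH, EtOH, argon) gives (2E)-1-(2,3-dihydroxy-4,5,6-trimethoxyphenyl)-3-phenylprop-2-en-1-one F5, and Ag2O (Et2O, Na2SO4, rt) oxidises the catechol to 4.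

**Step 4.** Alkylation of the hindered, weakly nucleophilic tertiary oxygen may be slow. Under the more basic conditions that would force it, the alkoxide can close onto the styryl ketone by 6-endo oxa-Michael addition (the flavanone-type closure of 2′-hydroxychalcones), and prolonged heating invites sigmatropic ester shifts in the cyclopentadiene. Fallback, from 1 back to 7, postpones the styryl group so that no Michael acceptor is present when the alkoxide is formed. IBX (DMF, rt) on 1 gives 3-acetyl-4,5,6-trimethoxycyclohexa-3,5-diene-1,2-dione F6. The conditions of step 3 give methyl (1S)-5-acetyl-1-hydroxy-2,3,4-trimethoxycyclopenta-2,4-diene-1-carboxylate F7. NaH and MeI (THF, 0 °C) give methyl (1S)-5-acetyl-1,2,3,4-tetramethoxycyclopenta-2,4-diene-1-carboxylate F8. Claisen–Schmidt condensation of F8 with 2 (NaOMe, MeOH, rt) installs the styryl group and returns to the route at 7.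

**Step 5.** Regiocontrol of the demethylation may be lost: cleavage can also occur at the C2 methoxy group (the vinylogous position of the delocalised cation) or at the C1 methoxy group, which can also reach boron bound to the C7 oxygen, and the strong Lewis acid may degrade the push–pull diene. Fallback, from 7 back to 9, replaces SN2 attack at the methyl group by addition–elimination at ring carbon C4. Pyrrolidine (MeOH, 0 °C → rt) displaces the C4 methoxy group, the most electrophilic β-position of the acyl enone, to give methyl (1S)-1,2,3-trimethoxy-5-[(2E)-3-phenylprop-2-enoyl]-4-(pyrrolidin-1-yl)cyclopenta-2,4-diene-1-carboxylate F9. Mild hydrolysis of this enaminone (1 M HCl, THF, 0 °C) gives 9.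

## Further compounds

F1 | step 3 | methyl (1RS)-1-hydroxy-2,3,4-trimethoxy-5-[(2E)-3-phenylprop-2-enoyl]cyclopenta-2,4-diene-1-carboxylate (racemate) | COC(=O)C1(O)C(OC)=C(OC)C(OC)=C1C(=O)/C=C/c1ccccc1
F2 | step 3 | methyl (1R)-1-hydroxy-2,3,4-trimethoxy-5-[(2E)-3-phenylprop-2-enoyl]cyclopenta-2,4-diene-1-carboxylate | COC(=O)[C@]1(O)C(OC)=C(OC)C(OC)=C1C(=O)/C=C/c1ccccc1
F3 | step 2 | 3-acetyl-2-hydroxy-4,5,6-trimethoxybenzaldehyde | O=Cc1c(O)c(C(C)=O)c(OC)c(OC)c1OC
F4 | step 2 | 1-(2,3-dihydroxy-4,5,6-trimethoxyphenyl)ethan-1-one | CC(=O)c1c(O)c(O)c(OC)c(OC)c1OC
F5 | step 2 | (2E)-1-(2,3-dihydroxy-4,5,6-trimethoxyphenyl)-3-phenylprop-2-en-1-one | O=C(/C=C/c1ccccc1)c1c(O)c(O)c(OC)c(OC)c1OC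
F6 | step 4 | 3-acetyl-4,5,6-trimethoxycyclohexa-3,5-diene-1,2-dione | CC(=O)C1=C(OC)C(OC)=C(OC)C(=O)C1=O
F7 | step 4 | methyl (1S)-5-acetyl-1-hydroxy-2,3,4-trimethoxycyclopenta-2,4-diene-1-carboxylate | COC(=O)[C@@]1(O)C(OC)=C(OC)C(OC)=C1C(C)=O
F8 | step 4 | methyl (1S)-5-acetyl-1,2,3,4-tetramethoxycyclopenta-2,4-diene-1-carboxylate | COC(=O)[C@@]1(OC)C(OC)=C(OC)C(OC)=C1C(C)=O
F9 | step 5 | methyl (1S)-1,2,3-trimethoxy-5-[(2E)-3-phenylprop-2-enoyl]-4-(pyrrolidin-1-yl)cyclopenta-2,4-diene-1-carboxylate | COC(=O)[C@@]1(OC)C(OC)=C(OC)C(N2CCCC2)=C1C(=O)/C=C/c1ccccc1
A1 | alternative 1 | methyl (1S)-1,2,3-trimethoxy-4-oxocyclopent-2-ene-1-carboxylate | COC(=O)[C@@]1(OC)C(OC)=C(OC)C(=O)C1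
A2 | alternative 2 | methyl 2,5,6-trimethoxy-4-oxo-3-[(2E)-3-phenylprop-2-enoyl]hexa-2,5-dienoate (enol-ether geometries not fixed) | COC(=O)C(OC)=C(C(=O)/C=C/c1ccccc1)C(=O)C(OC)=COC
A3 | alternative 3 | dimethyl squarate (3,4-dimethoxycyclobut-3-ene-1,2-dione) | COC1=C(OC)C(=O)C1=O
A4 | alternative 3 | methyl 1,2,3-trimethoxy-4-oxocyclobut-2-ene-1-carboxylate (racemic) | COC(=O)C1(OC)C(OC)=C(OC)C1=O
A5 | alternative 3 | methyl (2Z)-2,3,4-trimethoxy-5-oxopenta-2,4-dienoate (vinylketene) | COC(=O)/C(OC)=C(/OC)C(OC)=C=O
A6 | alternative 3 | dimethylsulfonium (3E)-2-oxo-4-phenylbut-3-en-1-ide | C[S+](C)[CH-]C(=O)/C=C/c1ccccc1
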